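All runs were computed for substances that don't exist, noise included.

- The constants are hidden from me, so I read rates from the two earlier runs, cedar and maple, which differ in their reagent charge.

| flask | starting material | second substrate | reagent | free catalyst | remark |
|---|---|---|---|---|---|
| cedar | 0.10 M | 1 equiv | 1 equiv | 1.5 mol% | run made earlier |
| maple | 0.10 M | 1 equiv | 2.2 equiv | 1.5 mol% | run made earlier |
| flask | 0.10 M | 1.00 equiv | 1.50 equiv | 1.5 mol% |  |

- cedar (time / d: target / %): 2.08: 24.7; 4.00: 34.5; 6.00: 40.0; 8.00: 41.7
- maple (time / d: target / %): 0.625: 20.8; 1.67: 40.3; 3.00: 51.9; 8.00: 67.5

(each reading ± 0.5 percentage points)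

- what may be going on: starting material + free catalyst <-> catalyst intermediate A; reagent + catalyst intermediate B -> free catalyst + second product; second substrate + free catalyst <-> catalyst intermediate B; reagent + catalyst intermediate A -> spent catalyst; reagent + catalyst intermediate A -> free catalyst + target
- no earlier run changes the charge of second substrate; that part of a forecast is a guess

- apparent order in reagent when 30% of the starting material are converted (percent change of the rate of making target for one percent more reagent charged)
- apparent order in second substrate when 30% of the starting material are converted (percent change of the rate of making target for one percent more second substrate charged)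

- Up to the first reading, cedar averages 0.0119 M d⁻¹ and maple 0.0333 M d⁻¹.
- Reagent use and catalyst loss can both slow a run, and these readings do not separate them. Taking target as conversion, the stretch of each run that spans 30% gives 0.00510 M d⁻¹ for cedar and 0.0187 M d⁻¹ for maple, so the slowing factors are 2.33 and 1.78.
- Over the last stretch, the factors reach 14.0 for cedar and 10.7 for maple, and the runs stand at 41.7% and 67.5% target.
- My carried quantity is the equal-conversion order, the logarithm of the maple-to-cedar rate ratio at 30% over the logarithm of their charge ratio: 1.64. This is an apparent order in reagent.
- Scaling cedar's rate by the flask's charge ratio raised to that order, I expect 0.00994 M d⁻¹ in the flask. Second substrate stands at one charge in both earlier runs, so I give no reading for it.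
- The forecast gives 1.6 and −0.65: “More second substrate burns reagent (about −0.4) and ties up catalyst (about −0.25), giving about −0.65. That second effect is a guess.”

- The flask gives 1.6 in reagent and −0.42 in second substrate.

    starting material + free catalyst ⇌ catalyst intermediate A (K = 4.80 L mol⁻¹, k = 1200 L mol⁻¹ h⁻¹)
    reagent + catalyst intermediate B → free catalyst + second product (k = 18.0 L mol⁻¹ h⁻¹)
    second substrate + free catalyst ⇌ catalyst intermediate B (K = 5.20 L mol⁻¹, k = 41.0 L mol⁻¹ h⁻¹)
    reagent + catalyst intermediate A → spent catalyst (k = 0.410 L mol⁻¹ h⁻¹)
    reagent + catalyst intermediate A → free catalyst + target (k = 23.0 L mol⁻¹ h⁻¹)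

- The flask reaches 30% conversion at 1.61 d and runs at 0.0107 M d⁻¹, faster than my 0.00994 M d⁻¹ from the order of 1.64. The forecast's −0.65 lies below the flask's −0.42. Of the two reverse steps, the largest single effect on that order comes from catalyst intermediate B returning to second substrate and free catalyst: with that reverse step removed, the flask's order is −3.8.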